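**Retrosynthetic overview**
1. The pyranone C-ring is cut in one operation into three components: o-iodophenol 5, aryl alkyne 7 and CO (which becomes C4), joined by a Pd-catalysed carbonylative Sonogashira annulation. This replaces the usual chalcone or Baker–Venkataraman disconnection.
2. Iodophenol 5 comes from iodination of 2,3,4,5-tetramethoxyphenol 4, which comes from ortho-lithiation/borylation/oxidation of 1,2,3,4-tetramethoxybenzene 1.
3. Alkyne 7 comes from Ohira–Bestmann homologation of 3-hydroxy-4,5-dimethoxybenzaldehyde 6; the 3'-OH is carried unprotected throughout.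
4. Ring order: the A and B rings are bought as arenes; only the C-ring is formed, last, in step 4.

Assumption: the target has no stereocentre and no stereogenic double bond, so "single enantiomer" is taken to mean the single achiral compound drawn; 1, 6 and all reagents are taken as commercially available.

**Step 1**
Reactants: 1 1,2,3,4-tetramethoxybenzene
Product: 4 2,3,4,5-tetramethoxyphenol, via 2,3,4,5-tetramethoxyphenyllithium 2 (not isolated), via dimethyl (2,3,4,5-tetramethoxyphenyl)boronate 3 (not isolated)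
Conditions: n-BuLi, TMEDA, THF, 0 °C; B(OMe)3, −78 °C to rt; AcOH, 30% H2O2, 0 °C to rt
Reagents that add atoms: hydrogen peroxide, OO
Why: Directed ortho-metalation at one of the two equivalent ring C–H positions (each ortho to OMe), borylation, then boronate oxidation with 1,2-aryl shift from B to O gives the phenol; no stereocentre is formed.

**Step 2**
Reactants: 4 2,3,4,5-tetramethoxyphenol
Product: 5 2-iodo-3,4,5,6-tetramethoxyphenol
Conditions: NIS (1.05 equiv), MeCN, −20 to 0 °C, dark
Reagents that add atoms: N-iodosuccinimide, O=C1CCC(=O)N1I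
Why: Electrophilic aromatic iodination (SEAr) can only occur at the single remaining ring C–H, which is ortho to the free OH, and low temperature with a mild N–I reagent limits oxidation of the electron-rich phenol to a quinone.

**Step 3**
Reactants: 6 3-hydroxy-4,5-dimethoxybenzaldehyde
Product: 7 5-ethynyl-2,3-dimethoxyphenol
Conditions: dimethyl (1-diazo-2-oxopropyl)phosphonate (1.3 equiv), K2CO3 (3 equiv), MeOH, 0 °C to rt; aq. NH4Cl work-up
Reagents that add atoms: Ohira–Bestmann reagent, dimethyl (1-diazo-2-oxopropyl)phosphonate, CC(=O)C(=[N+]=[N-])P(=O)(OC)OC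
Why: Seyferth–Gilbert homologation in the Ohira–Bestmann variant (olefination by the diazomethylphosphonate anion, N2 loss, 1,2-H shift of the alkylidene carbene) works here because the meta-phenoxide is not conjugated to the aldehyde, with the extra K2CO3 covering the free phenol.

**Step 4**
Reactants: 5 2-iodo-3,4,5,6-tetramethoxyphenol; 7 5-ethynyl-2,3-dimethoxyphenol
Product: 10 3'-hydroxy-5,6,7,8,4',5'-hexamethoxyflavone, via 2'-hydroxyaryl ynone 8 (not isolated), via β-diethylamino enone 9 (not isolated)
Conditions: PdCl2(dppf) (5 mol%), CO (20 atm), Et2NH, 120 °C (7 in 1.3 equiv)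
Reagents that add atoms: carbon monoxide, [C-]#[O+]
Why: Pd-catalysed carbonylative Sonogashira annulation (oxidative addition of the aryl iodide, CO insertion, alkynylation) gives ynone 8, and Et2NH adds to it to give enaminone 9, which the ortho-OH closes 6-endo with loss of Et2NH to the flavone and not the aurone; the extra meta-phenol on 7 should be tolerated because the reaction already runs on a free o-iodophenol in neat amine.

**Compound list**
1 | 1,2,3,4-tetramethoxybenzene | COc1ccc(OC)c(OC)c1OC | starting material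
2 | 2,3,4,5-tetramethoxyphenyllithium (formed in flask) | [Li]c1cc(OC)c(OC)c(OC)c1OC | intermediate
3 | dimethyl (2,3,4,5-tetramethoxyphenyl)boronate (formed in flask) | COB(OC)c1cc(OC)c(OC)c(OC)c1OC | intermediate
4 | 2,3,4,5-tetramethoxyphenol | COc1cc(O)c(OC)c(OC)c1OC | intermediate
5 | 2-iodo-3,4,5,6-tetramethoxyphenol | COc1c(O)c(I)c(OC)c(OC)c1OC | intermediate
6 | 3-hydroxy-4,5-dimethoxybenzaldehyde | COc1cc(C=O)cc(O)c1OC | starting material
7 | 5-ethynyl-2,3-dimethoxyphenol | COc1cc(C#C)cc(O)c1OC | intermediate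
8 | 1-(2-hydroxy-3,4,5,6-tetramethoxyphenyl)-3-(3-hydroxy-4,5-dimethoxyphenyl)prop-2-yn-1-one (2'-hydroxyaryl ynone, formed in flask) | COc1cc(C#CC(=O)c2c(O)c(OC)c(OC)c(OC)c2OC)cc(O)c1OC | intermediate
9 | (E)-3-(diethylamino)-1-(2-hydroxy-3,4,5,6-tetramethoxyphenyl)-3-(3-hydroxy-4,5-dimethoxyphenyl)prop-2-en-1-one (β-diethylamino enone, formed in flask; geometry has no consequence) | CCN(CC)/C(=C/C(=O)c1c(O)c(OC)c(OC)c(OC)c1OC)c1cc(O)c(OC)c(OC)c1 | intermediate
10 | 3'-hydroxy-5,6,7,8,4',5'-hexamethoxyflavone (achiral) | COc1cc(-c2cc(=O)c3c(OC)c(OC)c(OC)c(OC)c3o2)cc(O)c1OC | target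

**Totals**
Total step count: 4. Longest linear sequence: 3 steps (1 → 4 → 5 → 10; the other branch 6 → 7 → 10 is 2 steps).

**Three steps most likely to fail, with fallbacks**

Step 4 (carbonylative annulation) is the main risk: the aryl iodide is hindered and electron-rich, and non-carbonylative coupling to a benzofuran, aurone formation or protodeiodination could compete. The fallback gives up the Pd/CO disconnection and sets out from phenol 4 together with aldehyde 6. Friedel–Crafts/Fries C-acetylation of 4 at its only free ring position (Ac2O, BF3·OEt2, 70 °C, then aqueous hydrolysis of the BF2 chelate) gives 1-(2-hydroxy-3,4,5,6-tetramethoxyphenyl)ethan-1-one F1. Claisen–Schmidt condensation of this ketone with 6 (excess KOH, EtOH, rt) gives (E)-1-(2-hydroxy-3,4,5,6-tetramethoxyphenyl)-3-(3-hydroxy-4,5-dimethoxyphenyl)prop-2-en-1-one F2. Oxidative cyclisation of the 2'-hydroxychalcone (cat. I2, DMSO, 120 °C) then returns to the route at target 10.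

Step 2 (iodination) may fail because the very electron-rich para-methoxyphenol 4 can be oxidised by N–I reagents to a methoxybenzoquinone. The fallback sets out from 4 and replaces the electrophilic substitution by a directed metalation. Protection (MOMCl, i-Pr2NEt, CH2Cl2) gives 1-(methoxymethoxy)-2,3,4,5-tetramethoxybenzene F3. Ortho-lithiation at the only free position, directed by the OMOM group (n-BuLi, THF, −78 to 0 °C), followed by an I2 quench gives 1-iodo-2-(methoxymethoxy)-3,4,5,6-tetramethoxybenzene F4. Mild acid (HCl, MeOH, 40 °C) removes the acetal and returns to the route at iodophenol 5.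

Step 3 (homologation with a free phenol) may be sluggish as the phenoxide, and the free phenol is also the most exposed group in step 4. The fallback sets out from aldehyde 6 and switches to a protected series. Benzylation (BnBr, K2CO3, DMF) gives 3-(benzyloxy)-4,5-dimethoxybenzaldehyde F5, and Ohira–Bestmann homologation (K2CO3, MeOH) gives 1-(benzyloxy)-5-ethynyl-2,3-dimethoxybenzene F6. Carbonylative annulation of this alkyne with 5 under the step 4 conditions passes through 3-[3-(benzyloxy)-4,5-dimethoxyphenyl]-1-(2-hydroxy-3,4,5,6-tetramethoxyphenyl)prop-2-yn-1-one F7 and (E)-3-[3-(benzyloxy)-4,5-dimethoxyphenyl]-3-(diethylamino)-1-(2-hydroxy-3,4,5,6-tetramethoxyphenyl)prop-2-en-1-one F8, neither isolated, to 3'-(benzyloxy)-5,6,7,8,4',5'-hexamethoxyflavone F9. Hydrogenolysis (H2 1 atm, 10% Pd/C, EtOAc, rt, stopped after one equivalent to spare the C2=C3 bond) returns to the route at target 10.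

**Further compounds**
F1 | step 4 | 1-(2-hydroxy-3,4,5,6-tetramethoxyphenyl)ethan-1-one | CC(=O)c1c(O)c(OC)c(OC)c(OC)c1OC
F2 | step 4 | (E)-1-(2-hydroxy-3,4,5,6-tetramethoxyphenyl)-3-(3-hydroxy-4,5-dimethoxyphenyl)prop-2-en-1-one | COc1cc(/C=C/C(=O)c2c(O)c(OC)c(OC)c(OC)c2OC)cc(O)c1OC
F3 | step 2 | 1-(methoxymethoxy)-2,3,4,5-tetramethoxybenzene | COCOc1cc(OC)c(OC)c(OC)c1OC
F4 | step 2 | 1-iodo-2-(methoxymethoxy)-3,4,5,6-tetramethoxybenzene | COCOc1c(I)c(OC)c(OC)c(OC)c1OC
F5 | step 3 | 3-(benzyloxy)-4,5-dimethoxybenzaldehyde | COc1cc(C=O)cc(OCc2ccccc2)c1OC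
F6 | step 3 | 1-(benzyloxy)-5-ethynyl-2,3-dimethoxybenzene | COc1cc(C#C)cc(OCc2ccccc2)c1OC
F7 | step 3 | 3-[3-(benzyloxy)-4,5-dimethoxyphenyl]-1-(2-hydroxy-3,4,5,6-tetramethoxyphenyl)prop-2-yn-1-one | COc1cc(C#CC(=O)c2c(O)c(OC)c(OC)c(OC)c2OC)cc(OCc2ccccc2)c1OC
F8 | step 3 | (E)-3-[3-(benzyloxy)-4,5-dimethoxyphenyl]-3-(diethylamino)-1-(2-hydroxy-3,4,5,6-tetramethoxyphenyl)prop-2-en-1-one | CCN(CC)/C(=C/C(=O)c1c(O)c(OC)c(OC)c(OC)c1OC)c1cc(OCc2ccccc2)c(OC)c(OC)c1
F9 | step 3 | 3'-(benzyloxy)-5,6,7,8,4',5'-hexamethoxyflavone | COc1cc(-c2cc(=O)c3c(OC)c(OC)c(OC)c(OC)c3o2)cc(OCc2ccccc2)c1OC
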